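Retrosynthesis: the C10 isovalerate and C6 aroyl C–O bonds are cut first. The seven-membered ring (C1, C5–C10) is then opened at C9–C10, because C10 is an allylic carbinol set between the quaternary C1 and the Z-trisubstituted C8=C9 alkene of that ring, the retron of an alkenyl iodide–aldehyde (Nozaki–Hiyama–Kishi) coupling.
The cyclopentane is cut at C3=C4 (ring-closing metathesis; the alkene stands in for the C4 carbinol), C1–CH3, C1–C2 and C4–C5. This leads to a butenolide whose lactone ring ties the C10 carbonyl to the C6 oxygen, made from an acrylate (C1=C5 by metathesis) of an allylic alcohol that comes from (S)-2-vinyloxirane and acetylide (C7–C8).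
Forward order: C5–C9 chain with the Z-iodoalkene, butenolide ring, five-membered carbocycle fused cis to the lactone, reductive opening of the lactone, seven-membered ring last, then the C10 ester and release of the phenol.
Stereochemistry: C6 from the resolved epoxide; C5 by conjugate addition anti to the C6 substituent; C1 by methylation anti to the C5 substituent, which places the C10 and C6 arms cis; C4 by convex-face epoxidation and hydride opening; C10 in the ring closure; the Z alkene by chelation-controlled carboalumination.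

Key step: step 17

Numbering: atom labels follow the bicyclic product: C1 quaternary methyl carbon, C2 and C3 ring CH2, C4 isopropyl carbinol, C5 ring-fusion CH, C6 aroyloxy carbon, C7 CH2, C8 methyl alkene carbon, C9 alkene CH, C10 isovaleryloxy carbon.
Remark: 4-[(tert-butyldimethylsilyl)oxy]benzoic acid 22 is taken as a purchasable reagent; it is otherwise one silylation away from 4-hydroxybenzoic acid.

Step 1
Reactants: 1 rac-2-ethenyloxirane
Product: 2 (S)-2-ethenyloxirane
Conditions: (S,S)-(salen)Co(OAc) {[N,N'-bis(3,5-di-tert-butylsalicylidene)cyclohexane-1,2-diaminato]cobalt acetate, the enantiomer that consumes the R epoxide, assigned by analogy with methyloxirane} 0.5 mol%, H2O (0.55 equiv), neat, 0 °C to rt; distillation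
Reagents that add atoms: none
Why: Hydrolytic kinetic resolution (Jacobsen): the chiral trivalent cobalt salen complex hydrolyses the R epoxide much faster than the S epoxide, so the S enantiomer, which carries the future C6 configuration, remains and is distilled from the diol.

Step 2
Reactants: 2 (S)-2-ethenyloxirane
Product: 3 (R)-hex-1-en-5-yn-3-ol
Conditions: LiC≡CH·H2NCH2CH2NH2, DMSO, 0 °C to rt; H2O
Reagents that add atoms: lithium acetylide ethylenediamine complex, [Li]C#C.NCCN
Why: SN2 opening of the terminal epoxide by acetylide at the unsubstituted carbon (future C7) in a dipolar aprotic solvent, which favours direct over allylic attack and leaves the C6 stereocentre untouched.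

Step 3
Reactants: 3 (R)-hex-1-en-5-yn-3-ol
Product: 6 (3R,5Z)-6-iodo-5-methylhexa-1,5-dien-3-ol, via E-alkenylalane 4 (not isolated), via Z-oxaaluminacycle 5 (not isolated)
Conditions: AlMe3 (3.5 equiv), Cp2ZrCl2 (0.25 equiv), (CH2Cl)2, 0 °C to rt; then reflux; I2, THF, −30 °C; aq. Na2S2O3, Rochelle salt
Reagents that add atoms: trimethylaluminium, C[Al](C)C; iodine, II
Why: Zirconium-catalysed syn-methylalumination of the terminal alkyne (Negishi carboalumination) gives the E-alkenylalane, heating lets aluminium move to the side of the chelating C6 alkoxide, and iodinolysis with retention should give the Z-iodoalkene (iodine cis to C7) without touching C6.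

Step 4
Reactants: 6 (3R,5Z)-6-iodo-5-methylhexa-1,5-dien-3-ol
Product: 7 (3R,5Z)-6-iodo-5-methylhexa-1,5-dien-3-yl prop-2-enoate
Conditions: acryloyl chloride, Et3N, CH2Cl2, −20 to 0 °C
Reagents that add atoms: acryloyl chloride, C=CC(=O)Cl
Why: O-Acylation of the secondary allylic alcohol by an acid chloride (nucleophilic acyl substitution) takes place at oxygen, so C6 keeps its configuration.

Step 5
Reactants: 7 (3R,5Z)-6-iodo-5-methylhexa-1,5-dien-3-yl prop-2-enoate
Product: 8 (5R)-5-[(2Z)-3-iodo-2-methylprop-2-en-1-yl]furan-2(5H)-one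
Conditions: second-generation Grubbs catalyst (H2IMes)(PCy3)Cl2Ru=CHPh (5 mol%), CH2Cl2 (0.01 M), 40 °C
Reagents that add atoms: none
Why: Ring-closing metathesis between the acrylate and the vinyl group on C6 releases ethene and forms the butenolide (C1=C5), while the trisubstituted iodoalkene is too hindered and electron-poor to enter the metathesis.

Step 6
Reactants: 9 3-methylbutan-2-one; 10 2,4,6-tri(propan-2-yl)benzenesulfonohydrazide
Product: 11 N'-(3-methylbutan-2-ylidene)-2,4,6-tri(propan-2-yl)benzenesulfonohydrazide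
Conditions: MeOH, HCl (cat.), rt; crystallisation
Reagents that add atoms: none
Why: Acid-catalysed condensation of a ketone with a sulfonyl hydrazide (hydrazone formation) gives the crystalline arenesulfonylhydrazone needed for a Shapiro reaction.

Step 7
Reactants: 11 N'-(3-methylbutan-2-ylidene)-2,4,6-tri(propan-2-yl)benzenesulfonohydrazide; 8 (5R)-5-[(2Z)-3-iodo-2-methylprop-2-en-1-yl]furan-2(5H)-one
Product: 15 (4R,5R)-5-[(2Z)-3-iodo-2-methylprop-2-en-1-yl]-4-(3-methylbut-1-en-2-yl)oxolan-2-one, via 3-methylbut-1-en-2-yllithium 12 (not isolated), via (3-methylbut-1-en-2-yl)magnesium bromide 13 (not isolated), via silyl ketene acetal 14 (not isolated)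
Conditions: 11, n-BuLi (2.0 equiv), THF, −78 to 0 °C; MgBr2·OEt2, −78 °C; CuBr·SMe2 (10 mol%), Me3SiCl, then 8, −78 °C; aq. NH4Cl
Reagents that add atoms: none
Why: The Shapiro reaction gives the less substituted alkenyllithium, which after transmetalation to magnesium undergoes copper-catalysed, chlorosilane-accelerated conjugate addition to the butenolide on the face anti to the C6 substituent, so C5 is set with the new C4–C5 bond trans to C6–C7; the organomagnesium reagent should not exchange with the alkenyl iodide at −78 °C.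

Step 8
Reactants: 15 (4R,5R)-5-[(2Z)-3-iodo-2-methylprop-2-en-1-yl]-4-(3-methylbut-1-en-2-yl)oxolan-2-one
Product: 16 (3S,4R,5R)-5-[(2Z)-3-iodo-2-methylprop-2-en-1-yl]-4-(3-methylbut-1-en-2-yl)-3-(prop-2-en-1-yl)oxolan-2-one
Conditions: lithium diisopropylamide, THF, −78 °C; allyl bromide, DMPU, −78 to −30 °C
Reagents that add atoms: allyl bromide (3-bromoprop-1-ene), C=CCBr
Why: Lactone enolate alkylation (SN2 on the allylic bromide) brings in C2 and C3; the new centre at C1 (expected trans to the C5 substituent) is planarised again in the next step, so its configuration does not matter.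

Step 9
Reactants: 16 (3S,4R,5R)-5-[(2Z)-3-iodo-2-methylprop-2-en-1-yl]-4-(3-methylbut-1-en-2-yl)-3-(prop-2-en-1-yl)oxolan-2-one
Product: 17 (3R,4S,5R)-5-[(2Z)-3-iodo-2-methylprop-2-en-1-yl]-3-methyl-4-(3-methylbut-1-en-2-yl)-3-(prop-2-en-1-yl)oxolan-2-one
Conditions: lithium diisopropylamide, THF, −78 °C; MeI, DMPU, −78 to −20 °C
Reagents that add atoms: iodomethane, CI
Why: Second lactone enolate alkylation: iodomethane approaches the trisubstituted enolate anti to the bulky alkenyl group on the neighbouring C5, so the methyl group ends trans and the allyl group cis to it, which fixes the quaternary C1 with the C10 carbonyl and the C6 arm cis.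

Step 10
Reactants: 17 (3R,4S,5R)-5-[(2Z)-3-iodo-2-methylprop-2-en-1-yl]-3-methyl-4-(3-methylbut-1-en-2-yl)-3-(prop-2-en-1-yl)oxolan-2-one
Product: 18 (1R,4R,5S)-4-[(2Z)-3-iodo-2-methylprop-2-en-1-yl]-1-methyl-6-(propan-2-yl)-3-oxabicyclo[3.3.0]oct-6-en-2-one
Conditions: second-generation Grubbs catalyst (H2IMes)(PCy3)Cl2Ru=CHPh (5–10 mol%), toluene (0.005 M), 80 °C
Reagents that add atoms: none
Why: Ring-closing metathesis between the allyl group on C1 and the 1,1-disubstituted alkene on C5, which are cis after step 9, releases ethene and closes the cyclopentene with the isopropyl group on the C3=C4 bond, giving the cis-fused bicycle without change at any stereocentre.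

Step 11
Reactants: 18 (1R,4R,5S)-4-[(2Z)-3-iodo-2-methylprop-2-en-1-yl]-1-methyl-6-(propan-2-yl)-3-oxabicyclo[3.3.0]oct-6-en-2-one
Product: 19 convex-face 6,7-epoxide of 18 (oxirane oxygen cis to the C1 methyl group and to H-5)
Conditions: mCPBA, NaHCO3, CH2Cl2, 0 °C
Reagents that add atoms: 3-chloroperoxybenzoic acid, O=C(OO)c1cccc(Cl)c1
Why: Prilezhaev epoxidation by the peracid takes place at the electron-rich trisubstituted ring alkene from the convex face of the cis-fused bicycle, anti to the lactone ring and the C5–C6 bond, which puts the oxygen on C4 cis to the C1 methyl group; the iodoalkene is deactivated by the halogen.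

Step 12
Reactants: 19 convex-face 6,7-epoxide of 18
Product: 20 (1S,2S,3R)-3-(hydroxymethyl)-2-[(1R,3Z)-1-hydroxy-4-iodo-3-methylbut-3-en-1-yl]-3-methyl-1-(propan-2-yl)cyclopentan-1-ol
Conditions: LiEt3BH (6 equiv), THF, 0 °C to rt; H2O
Reagents that add atoms: none
Why: Hydride reduction with LiEt3BH opens the epoxide by SN2 attack at the secondary C3, so the C4–O bond and its configuration are kept as the tertiary alcohol, and reduces the lactone to the C10 and C6 alcohols; the alkenyl iodide should not react with the borohydride.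

Step 13
Reactants: 20 (1S,2S,3R)-3-(hydroxymethyl)-2-[(1R,3Z)-1-hydroxy-4-iodo-3-methylbut-3-en-1-yl]-3-methyl-1-(propan-2-yl)cyclopentan-1-ol
Product: 21 (1S,2S,3R)-2-[(1R,3Z)-1-hydroxy-4-iodo-3-methylbut-3-en-1-yl]-3-methyl-1-(propan-2-yl)-3-{[(triethylsilyl)oxy]methyl}cyclopentan-1-ol
Conditions: Et3SiCl (1.05 equiv), imidazole, CH2Cl2, −40 to 0 °C
Reagents that add atoms: chlorotriethylsilane, CC[Si](Cl)(CC)CC
Why: Silylation of an alcohol with a silyl chloride is fastest at the primary C10 hydroxyl, while the secondary C6 hydroxyl next to the branched C5 and the tertiary C4 hydroxyl react much more slowly at low temperature.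

Step 14
Reactants: 21 (1S,2S,3R)-2-[(1R,3Z)-1-hydroxy-4-iodo-3-methylbut-3-en-1-yl]-3-methyl-1-(propan-2-yl)-3-{[(triethylsilyl)oxy]methyl}cyclopentan-1-ol; 22 4-[(tert-butyldimethylsilyl)oxy]benzoic acid
Product: 24 (1R,3Z)-1-[(1S,2R,5S)-5-hydroxy-2-methyl-5-(propan-2-yl)-2-{[(triethylsilyl)oxy]methyl}cyclopentyl]-4-iodo-3-methylbut-3-en-1-yl 4-[(tert-butyldimethylsilyl)oxy]benzoate, via mixed anhydride 23 (not isolated)
Conditions: 22, 2,4,6-trichlorobenzoyl chloride, Et3N, toluene, rt; then 21, DMAP, toluene, 40 °C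
Reagents that add atoms: none
Why: Yamaguchi esterification through the mixed anhydride acylates the hindered secondary C6 alcohol at oxygen, so C6 keeps its configuration, and the tertiary C4 alcohol is too hindered to react.

Step 15
Reactants: 24 the C10 triethylsilyl ether C6 ester
Product: 25 (1R,3Z)-1-[(1S,2R,5S)-5-hydroxy-2-(hydroxymethyl)-2-methyl-5-(propan-2-yl)cyclopentyl]-4-iodo-3-methylbut-3-en-1-yl 4-[(tert-butyldimethylsilyl)oxy]benzoate
Conditions: pyridinium p-toluenesulfonate, MeOH/CH2Cl2, 0 °C to rt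
Reagents that add atoms: none
Why: Acid-catalysed methanolysis removes the primary triethylsilyl ether, while the aryl tert-butyldimethylsilyl ether and the ester are stable to mild acid.

Step 16
Reactants: 25 the C10 primary alcohol
Product: 26 (1R,3Z)-1-[(1S,2R,5S)-2-formyl-5-hydroxy-2-methyl-5-(propan-2-yl)cyclopentyl]-4-iodo-3-methylbut-3-en-1-yl 4-[(tert-butyldimethylsilyl)oxy]benzoate
Conditions: Dess–Martin periodinane, NaHCO3, CH2Cl2, 0 °C to rt
Reagents that add atoms: none
Why: Dess–Martin oxidation converts the primary neopentyl alcohol to the aldehyde, the tertiary alcohol cannot be oxidised, and the aldehyde on the quaternary C1 has no α-hydrogen to epimerise.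

Step 17
Reactants: 26 the C1 formyl cyclopentane with the Z-iodoalkenyl arm on C5
Product: 27 (1S,3aR,4R,8R,8aS)-1,4-dihydroxy-3a,6-dimethyl-1-(propan-2-yl)-1,2,3,3a,4,7,8,8a-octahydroazulen-8-yl 4-[(tert-butyldimethylsilyl)oxy]benzoate
Conditions: CrCl2 (8 equiv), NiCl2 (2 mol%), degassed DMSO (0.005 M), rt; H2O
Reagents that add atoms: none
Why: Zerovalent nickel, formed from NiCl2 by divalent chromium, inserts into the C9–I bond with retention of the Z geometry, the alkenyl group passes to trivalent chromium, and the alkenylchromium adds to the C10 aldehyde to give a chromium alkoxide that is protonated on work-up. The closest known reaction type is the intramolecular Nozaki–Hiyama–Kishi alkenyl iodide–aldehyde coupling used for medium rings. The seven-membered ring closes in 7-exo-trig fashion at the carbonyl carbon, helped by the cis placement of the two arms on C1 and C5 and by the Z alkene, which points C9 toward C10. The new C10 stereocentre is controlled by the adjacent quaternary C1 within the cis-fused transition state: the chromium-bound oxygen should take the convex side next to the C1 methyl group and leave the aldehyde hydrogen under the five-membered ring, which gives the 10-hydroxyl cis to that methyl group. The step needs chemoselectivity for the aldehyde over the aryl ester, the silyl ether and the free tertiary alcohol, which the low basicity and carbonyl selectivity of organochromium reagents secure, and high dilution holds back intermolecular coupling.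

Step 18
Reactants: 27 the C10 allylic alcohol
Product: 28 (1S,3aR,4R,8R,8aS)-1-hydroxy-3a,6-dimethyl-4-[(3-methylbutanoyl)oxy]-1-(propan-2-yl)-1,2,3,3a,4,7,8,8a-octahydroazulen-8-yl 4-[(tert-butyldimethylsilyl)oxy]benzoate
Conditions: 3-methylbutanoic anhydride, Et3N, DMAP, CH2Cl2, rt
Reagents that add atoms: 3-methylbutanoic anhydride, CC(C)CC(=O)OC(=O)CC(C)C
Why: DMAP-catalysed acyl transfer (Steglich-type acylation) esterifies the secondary allylic C10 alcohol at oxygen with retention, and the tertiary C4 alcohol does not react.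

Step 19
Reactants: 28 the silyl-protected diester
Product: 29 (1S,3aR,4R,8R,8aS)-1-hydroxy-3a,6-dimethyl-4-[(3-methylbutanoyl)oxy]-1-(propan-2-yl)-1,2,3,3a,4,7,8,8a-octahydroazulen-8-yl 4-hydroxybenzoate
Conditions: tetrabutylammonium fluoride, AcOH (1:1), THF, 0 °C
Reagents that add atoms: none
Why: Fluoride-mediated desilylation cleaves the aryl silyl ether quickly through Si–F bond formation, and the acetic acid buffer keeps the two esters and the allylic system intact.

Compound list
1 | rac-2-ethenyloxirane (butadiene monoxide) | C=CC1CO1 | starting material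
2 | (S)-2-ethenyloxirane | C=C[C@H]1CO1 | intermediate
3 | (R)-hex-1-en-5-yn-3-ol | C=C[C@H](O)CC#C | intermediate
4 | E-alkenylalane: dimethylaluminium alkoxide of (3R,5E)-6-(dimethylalumanyl)-5-methylhexa-1,5-dien-3-ol | C=C[C@H](O[Al](C)C)C/C(C)=C/[Al](C)C | intermediate (not isolated)
5 | Z-oxaaluminacycle: six-membered cyclic methylalane with aluminium bound to the C6 oxygen and to C9 | C=C[C@H]1C/C(C)=C\[Al](C)O1 | intermediate (not isolated)
6 | (3R,5Z)-6-iodo-5-methylhexa-1,5-dien-3-ol | C=C[C@H](O)C/C(C)=C\I | intermediate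
7 | (3R,5Z)-6-iodo-5-methylhexa-1,5-dien-3-yl prop-2-enoate | C=CC(=O)O[C@@H](C=C)C/C(C)=C\I | intermediate
8 | (5R)-5-[(2Z)-3-iodo-2-methylprop-2-en-1-yl]furan-2(5H)-one | O=C1C=C[C@@H](C/C(C)=C\I)O1 | intermediate
9 | 3-methylbutan-2-one | CC(C)C(C)=O | starting material
10 | 2,4,6-tri(propan-2-yl)benzenesulfonohydrazide | CC(C)c1cc(C(C)C)c(S(=O)(=O)NN)c(C(C)C)c1 | starting material
11 | N'-(3-methylbutan-2-ylidene)-2,4,6-tri(propan-2-yl)benzenesulfonohydrazide | CC(C)C(C)=NNS(=O)(=O)c1c(C(C)C)cc(C(C)C)cc1C(C)C | intermediate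
12 | (3-methylbut-1-en-2-yl)lithium | [Li]C(=C)C(C)C | intermediate (not isolated)
13 | (3-methylbut-1-en-2-yl)magnesium bromide | Br[Mg]C(=C)C(C)C | intermediate (not isolated)
14 | trimethylsilyl ketene acetal of 15 | C[Si](C)(C)OC1=C[C@H](C(=C)C(C)C)[C@@H](C/C(C)=C\I)O1 | intermediate (not isolated)
15 | (4R,5R)-5-[(2Z)-3-iodo-2-methylprop-2-en-1-yl]-4-(3-methylbut-1-en-2-yl)oxolan-2-one | O=C1C[C@H](C(=C)C(C)C)[C@@H](C/C(C)=C\I)O1 | intermediate
16 | (3S,4R,5R)-5-[(2Z)-3-iodo-2-methylprop-2-en-1-yl]-4-(3-methylbut-1-en-2-yl)-3-(prop-2-en-1-yl)oxolan-2-one | O=C1[C@@H](CC=C)[C@H](C(=C)C(C)C)[C@@H](C/C(C)=C\I)O1 | intermediate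
17 | (3R,4S,5R)-5-[(2Z)-3-iodo-2-methylprop-2-en-1-yl]-3-methyl-4-(3-methylbut-1-en-2-yl)-3-(prop-2-en-1-yl)oxolan-2-one | O=C1[C@](C)(CC=C)[C@H](C(=C)C(C)C)[C@@H](C/C(C)=C\I)O1 | intermediate
18 | (1R,4R,5S)-4-[(2Z)-3-iodo-2-methylprop-2-en-1-yl]-1-methyl-6-(propan-2-yl)-3-oxabicyclo[3.3.0]oct-6-en-2-one | O=C1[C@]2(C)CC=C(C(C)C)[C@@H]2[C@@H](C/C(C)=C\I)O1 | intermediate
19 | convex-face 6,7-epoxide of 18 (oxirane oxygen cis to the C1 methyl group and H-5) | O=C1[C@]2(C)C[C@H]3O[C@@]3(C(C)C)[C@@H]2[C@@H](C/C(C)=C\I)O1 | intermediate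
20 | (1S,2S,3R)-3-(hydroxymethyl)-2-[(1R,3Z)-1-hydroxy-4-iodo-3-methylbut-3-en-1-yl]-3-methyl-1-(propan-2-yl)cyclopentan-1-ol | OC[C@]1(C)CC[C@](O)(C(C)C)[C@@H]1[C@H](O)C/C(C)=C\I | intermediate
21 | (1S,2S,3R)-2-[(1R,3Z)-1-hydroxy-4-iodo-3-methylbut-3-en-1-yl]-3-methyl-1-(propan-2-yl)-3-{[(triethylsilyl)oxy]methyl}cyclopentan-1-ol | CC[Si](CC)(CC)OC[C@]1(C)CC[C@](O)(C(C)C)[C@@H]1[C@H](O)C/C(C)=C\I | intermediate
22 | 4-[(tert-butyldimethylsilyl)oxy]benzoic acid | CC(C)(C)[Si](C)(C)Oc1ccc(cc1)C(=O)O | starting material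
23 | 4-[(tert-butyldimethylsilyl)oxy]benzoic 2,4,6-trichlorobenzoic anhydride | CC(C)(C)[Si](C)(C)Oc1ccc(cc1)C(=O)OC(=O)c1c(Cl)cc(Cl)cc1Cl | intermediate (not isolated)
24 | (1R,3Z)-1-[(1S,2R,5S)-5-hydroxy-2-methyl-5-(propan-2-yl)-2-{[(triethylsilyl)oxy]methyl}cyclopentyl]-4-iodo-3-methylbut-3-en-1-yl 4-[(tert-butyldimethylsilyl)oxy]benzoate | CC[Si](CC)(CC)OC[C@]1(C)CC[C@](O)(C(C)C)[C@@H]1[C@H](OC(=O)c2ccc(O[Si](C)(C)C(C)(C)C)cc2)C/C(C)=C\I | intermediate
25 | (1R,3Z)-1-[(1S,2R,5S)-5-hydroxy-2-(hydroxymethyl)-2-methyl-5-(propan-2-yl)cyclopentyl]-4-iodo-3-methylbut-3-en-1-yl 4-[(tert-butyldimethylsilyl)oxy]benzoate | OC[C@]1(C)CC[C@](O)(C(C)C)[C@@H]1[C@H](OC(=O)c2ccc(O[Si](C)(C)C(C)(C)C)cc2)C/C(C)=C\I | intermediate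
26 | (1R,3Z)-1-[(1S,2R,5S)-2-formyl-5-hydroxy-2-methyl-5-(propan-2-yl)cyclopentyl]-4-iodo-3-methylbut-3-en-1-yl 4-[(tert-butyldimethylsilyl)oxy]benzoate | O=C[C@]1(C)CC[C@](O)(C(C)C)[C@@H]1[C@H](OC(=O)c2ccc(O[Si](C)(C)C(C)(C)C)cc2)C/C(C)=C\I | intermediate
27 | (1S,3aR,4R,8R,8aS)-1,4-dihydroxy-3a,6-dimethyl-1-(propan-2-yl)-1,2,3,3a,4,7,8,8a-octahydroazulen-8-yl 4-[(tert-butyldimethylsilyl)oxy]benzoate | CC1=C[C@@H](O)[C@]2(C)CC[C@](O)(C(C)C)[C@@H]2[C@H](OC(=O)c3ccc(O[Si](C)(C)C(C)(C)C)cc3)C1 | intermediate
28 | (1S,3aR,4R,8R,8aS)-1-hydroxy-3a,6-dimethyl-4-[(3-methylbutanoyl)oxy]-1-(propan-2-yl)-1,2,3,3a,4,7,8,8a-octahydroazulen-8-yl 4-[(tert-butyldimethylsilyl)oxy]benzoate | CC1=C[C@@H](OC(=O)CC(C)C)[C@]2(C)CC[C@](O)(C(C)C)[C@@H]2[C@H](OC(=O)c3ccc(O[Si](C)(C)C(C)(C)C)cc3)C1 | intermediate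
29 | (1S,3aR,4R,8R,8aS)-1-hydroxy-3a,6-dimethyl-4-[(3-methylbutanoyl)oxy]-1-(propan-2-yl)-1,2,3,3a,4,7,8,8a-octahydroazulen-8-yl 4-hydroxybenzoate (CNP0086724.1) | CC1=C[C@@H](OC(=O)CC(C)C)[C@]2(C)CC[C@](O)(C(C)C)[C@@H]2[C@H](OC(=O)c2ccc(O)cc2)C1 | target

Total step count: 19. Longest linear sequence: 18 steps (steps 1–5 and 7–19, from 1 to 29); step 6 prepares the hydrazone for step 7.

Steps most likely to fail

Step 17. The ring may close with poor or reversed facial selectivity at the C10 aldehyde, so that the 10-epimer forms. The fallback sets out from 26. The ring closure is run as before and its product, the 10-epimer F6 alone or mixed with 27, is oxidised with Dess–Martin periodinane to the enone F7. The ketone is then reduced with catecholborane and (S)-2-methyl-CBS-oxazaborolidine (Corey–Bakshi–Shibata reduction), in which the quaternary C1 should act as the large group and the alkene carbon C9 as the small one, so that the reagent and not the ring decides the C10 configuration. The route is rejoined at 27.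

Step 3. The chelation-driven E-to-Z isomerisation of the alkenylalane may stay incomplete, or the allylic aluminium alkoxide may degrade on long heating, so that geometric purity is lost. The fallback sets out from 3. Double deprotonation (n-BuLi, 2 equiv) and Me3SiCl give the O,C-bis(trimethylsilyl) enyne F1, in which the protected oxygen can no longer steer the aluminium. Zirconium-catalysed syn-methylalumination (AlMe3, Cp2ZrCl2, 0 °C, short time) places aluminium on the silicon-bearing carbon, and acidic protonolysis gives the (Z)-alkenylsilane alcohol F2 with the chain cis to silicon and the silyl ether cleaved. Iododesilylation with N-iodosuccinimide in 1,1,1,3,3,3-hexafluoropropan-2-ol, which goes with retention, rejoins the route at 6.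

Step 7. Halogen–metal exchange or coupling at the alkenyl iodide may compete, and the hindered α-branched alkenyl nucleophile may add sluggishly. The fallback sets out from 8 and brings in C4 as an acyl anion equivalent. 2-(Propan-2-yl)-1,3-dithiane F3 (from 2-methylpropanal and propane-1,3-dithiol, BF3·OEt2) is lithiated with n-BuLi and added 1,4 to 8 in THF/DMPU, anti to the C6 substituent, to give the dithianyl lactone F4. Removal of the dithiane with iodomethane and CaCO3 in aqueous acetonitrile gives the isobutyryl lactone F5. Takai–Lombardo methylenation (Zn, CH2Br2, TiCl4), which is non-basic and spares the lactone, turns the ketone into the 3-methylbut-1-en-2-yl group and rejoins the route at 15.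

Further compounds
F1 | step 3 | (R)-trimethyl{[6-(trimethylsilyl)hex-1-en-5-yn-3-yl]oxy}silane | C=C[C@H](O[Si](C)(C)C)CC#C[Si](C)(C)C
F2 | step 3 | (3R,5Z)-5-methyl-6-(trimethylsilyl)hexa-1,5-dien-3-ol | C=C[C@H](O)C/C(C)=C\[Si](C)(C)C
F3 | step 7 | 2-(propan-2-yl)-1,3-dithiane | CC(C)C1SCCCS1
F4 | step 7 | (5R)-4,5-trans-5-[(2Z)-3-iodo-2-methylprop-2-en-1-yl]-4-[2-(propan-2-yl)-1,3-dithian-2-yl]oxolan-2-one | O=C1C[C@H](C2(C(C)C)SCCCS2)[C@@H](C/C(C)=C\I)O1
F5 | step 7 | (5R)-4,5-trans-5-[(2Z)-3-iodo-2-methylprop-2-en-1-yl]-4-(2-methylpropanoyl)oxolan-2-one | O=C1C[C@H](C(=O)C(C)C)[C@@H](C/C(C)=C\I)O1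
F6 | step 17 | 10-epimer of 27 (C10 hydroxyl trans to the C1 methyl group) | CC1=C[C@H](O)[C@]2(C)CC[C@](O)(C(C)C)[C@@H]2[C@H](OC(=O)c3ccc(O[Si](C)(C)C(C)(C)C)cc3)C1
F7 | step 17 | C10 ketone (enone) corresponding to 27 | CC1=CC(=O)[C@]2(C)CC[C@](O)(C(C)C)[C@@H]2[C@H](OC(=O)c3ccc(O[Si](C)(C)C(C)(C)C)cc3)C1
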